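common to all: substrate 0.40 M

| flask | reagent | temperature | remark | time |
|---|---|---|---|---|
| autumn | 1.1 equiv | 8 °C | run made earlier |  |
| summer | 1.8 equiv | 24 °C | run made earlier |  |
| blue | 0.800 equiv | 30 °C |  | 2.0 min |
| amber | 0.800 equiv | 15 °C |  | 2.0 min |
| green | 0.800 equiv | 0 °C |  | 2.0 min |
| red | 0.800 equiv |  | at 0 °C until 40 s, from then on at 30 °C | 2.0 min |

autumn run (percent of the substrate charged)

| time / min | single product / % | substrate / % |
|---|---|---|
| 0.500 | 20.9 | 23.8 |
| 0.667 | 21.3 | 24.0 |
| 1.00 | 21.0 | 24.2 |
| 1.33 | 21.3 | 24.0 |
| 2.50 | 21.6 | 24.3 |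
| 4.00 | 21.0 | 24.0 |
| 6.00 | 21.8 | 23.5 |

summer run (percent of the substrate charged)

| time / s | single product / % | substrate / % |
|---|---|---|
| 15.0 | 10.4 | 1.1 |
| 30.0 | 10.4 | 1.3 |
| 50.0 | 10.0 | 0.9 |
| 60.0 | 10.7 | 1.0 |
| 80.0 | 10.1 | 0.9 |
| 90.0 | 10.6 | 1.0 |
| 120 | 10.3 | 0.7 |

(scatter of a reading: 0.3 percentage points)

* the flask that comes out highest in amount of single product, in percent of the substrate charged, or "all alike" when all lie within 1.5 percentage points (blue / amber / green / red / all alike)
* single product at the end, in percent of the substrate charged, blue
* single product at the end, in percent of the substrate charged, amber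
* single product at the end, in percent of the substrate charged, green
* single product at the end, in percent of the substrate charged, red

- the numbers in the tables scatter by 0.3 percentage points (one standard deviation)

The autumn run lies flat from its first reading at 0.500 min, with mean substrate 0.240 and single product 0.213, as fractions of the charge. The summer run is flat too, at 0.00986 and 0.104.

Suppose reagent is the limiting reagent and its charge is wholly used. Each substrate lost then takes one reagent, and the surplus goes on to make bis adduct, 0.340 in autumn. The rest of the loss took no further reagent, so take it as an isomer of the product: 0.208 in autumn and 0.0767 in summer.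

Two amounts now matter, isomer and single product. Their quotient, the plateau ratio, is 0.977 at 8 °C and 0.741 at 24 °C, lower in the hotter run. Single product holds one part in one plus this ratio of the pool, which is single product plus isomer.

Carried on at the same fall per degree, the ratio is 1.12 for green, 0.866 for amber and, for blue, a plateau ratio of 0.668. This reckoning assumes autumn's pool, 0.421, for these flasks. Green then gives 0.198, amber 0.225 and blue 0.252, the highest. Red spends its first 40 s at green's temperature and the rest at blue's, so this reckoning places it between green's 0.198 and blue's 0.252.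

The forecast runs the other way: blue 3 %, amber 9 %, green 25 %, red 22 %, with green highest, holding that “a competing sink takes most of it”.

Blue comes out highest at 27.0 %, then amber 23.1 %, red 23.0 % and green 18.7 %.

    substrate + reagent → single product (k = 1.80 M⁻¹ s⁻¹, Ea = 46.0 kJ mol⁻¹)
    reagent + single product → bis adduct (k = 1.90 M⁻¹ s⁻¹, Ea = 40.0 kJ mol⁻¹)
    reagent ⇌ dormant form (K = 0.730, k = 0.0140 s⁻¹, Ea = 81.0 kJ mol⁻¹, ΔH = −40.0 kJ mol⁻¹)
    single product ⇌ isomer of the product (K = 1.10, k = 0.130 s⁻¹, Ea = 76.0 kJ mol⁻¹, ΔH = −10.0 kJ mol⁻¹)
    (constants at 0 °C)

In green, the forward step from single product to isomer has a half-life of 0.089 min at 0.0135 min, short against 2.0 min. Blue's pool divided by one plus the carried ratio gives 0.277. Red at its change of temperature, 0.667 min, holds reagent at 0.0466 % of its own charge, single product 18.6 % and isomer 20.4 %. That pool divided the same way gives 0.234, and red ends with single product at 23.0 %.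

(The readings stem from a simulated flask from invented constants; scatter was added.)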